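## Retrosynthetic overview

1. Target 12 ⇒ tetracyclic lactone 9 + 4‑acetoxybenzaldehyde: the E‑benzylidene is made last by aldol condensation.
2. 9 ⇒ spiro‑butenolide lactol (from 8): a biomimetic intramolecular oxa‑Michael addition closes the tetrahydrofuran acetal ring and sets C1 and C10.
3. 8 ⇒ Z‑γ,δ‑epoxy dienoate 6: selenolate epoxide opening with lactonisation, then selenoxide elimination, closes the spiro‑γ‑lactone, sets C8 and places C6=C7.
4. 6 ⇒ genipin (1) by C10 oxidation, C1 silylation, Z‑olefination and β‑face epoxidation; C5 and C9 come from the chiral pool.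
5. Ring order: cyclopentene + dihydropyran (bought as genipin) → spiro‑γ‑lactone → tetrahydrofuran acetal.

Assumption: genipin (commercial, (1R,4aS,7aS)) is accepted as a chiral‑pool starting material, which makes this a chiral‑pool (semi)synthesis and not a de novo one; its C5/C9 configuration (S,S) is that of the target.

Iridoid numbering is used throughout: C1 acetal; C3=C4 enol ether (C4 bears CO2Me); C5/C9 ring fusion; C6=C7; C8 spiro carbon; C10 O–CH; C11 lactone α‑carbon; C12 lactone C=O; C13 benzylidene CH. "β" means the face carrying H‑5 and H‑9.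

## Route

**Step 1**
Reactants: 1, genipin
Product: 2, 10‑oxogenipin: methyl (1R,4aS,7aS)‑7‑formyl‑1‑hydroxy‑1,4a,5,7a‑tetrahydrocyclopenta[c]pyran‑4‑carboxylate
Conditions: activated MnO2 (excess), CH2Cl2, rt
Reagents that add atoms: none
Why: MnO2 allylic oxidation takes only the primary allylic C10–OH to the enal; the non‑allylic lactol OH and all stereocentres are untouched.

**Step 2**
Reactants: 2
Product: 3, methyl (1S,4aS,7aS)‑1‑(tert‑butyldimethylsilyloxy)‑7‑formyl‑1,4a,5,7a‑tetrahydrocyclopenta[c]pyran‑4‑carboxylate (1β‑OTBS, same spatial arrangement as genipin)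
Conditions: TBSCl, imidazole, DMF, 0 °C → rt
Reagents that add atoms: TBSCl, CC(C)(C)[Si](C)(C)Cl
Why: Silylation of the only remaining OH masks the base‑sensitive lactol as a silyl acetal; the anomer ratio is irrelevant because C1 is re‑equilibrated in step 7.

**Step 3**
Reactants: 3; 4, methyl bis(2,2,2‑trifluoroethyl)phosphonoacetate
Product: 5, methyl (1S,4aS,7aS)‑1‑(TBSO)‑7‑[(1Z)‑3‑methoxy‑3‑oxoprop‑1‑enyl]‑1,4a,5,7a‑tetrahydrocyclopenta[c]pyran‑4‑carboxylate (Z‑dienoate)
Conditions: 4, KHMDS, 18‑crown‑6, THF, −78 °C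
Reagents that add atoms: 4, COC(=O)CP(=O)(OCC(F)(F)F)OCC(F)(F)F (delivers =CH–CO2Me, i.e. C11 and C12)
Why: Still–Gennari (Z‑selective Horner–Wadsworth–Emmons) olefination of the enal gives the Z‑enoate needed for later lactonisation onto C8.

**Step 4**
Reactants: 5
Product: 6, the 7β,8β‑epoxide of 5 (7S,8R): Z‑γ,δ‑epoxy‑α,β‑unsaturated ester
Conditions: mCPBA, NaHCO3, CH2Cl2, 0 °C → rt
Reagents that add atoms: mCPBA, O=C(OO)c1cccc(Cl)c1
Why: Prilezhaev epoxidation should attack the distal trisubstituted C7=C8 in preference to the electron‑poor C10=C11 and the push–pull C3=C4, from the convex β face anti to the dihydropyran, which fixes the C8–O bond in its final configuration.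

**Step 5**
Reactants: 6
Product: 7, 7α‑phenylseleno spiro‑butenolide: C8 is the γ‑carbon of a but‑2‑enolide (O–C8 β, C10=C11, C12=O), SePh on C7 (7R,8R), 1β‑OTBS retained
Conditions: (PhSe)2, NaBH4, MeOH/THF, 0 °C (preform PhSeNa), then 6, rt
Reagents that add atoms: diphenyl diselenide, c1ccc(cc1)[Se][Se]c1ccccc1
Why: Selenolate SN2 opening at the secondary C7 (inversion there, C8–O retained) releases the tertiary C8 alkoxide, which lactonises onto the Z‑ester with loss of MeOH to form the spiro‑butenolide.

**Step 6**
Reactants: 7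
Product: 8, 1β‑OTBS spiro‑butenolide diene (C6=C7 and C10=C11; C8 R, lactone O on the β face)
Conditions: 30% H2O2, pyridine, CH2Cl2, 0 °C → rt
Reagents that add atoms: none
Why: Selenoxide syn‑elimination (Sharpless–Reich allylic transposition) can only take a C6 hydrogen, giving C6=C7 without touching C8; any selenolate conjugate adduct reverts to the butenolide under the same conditions.

**Step 7**
Reactants: 8
Product: 9, tetracyclic lactone (the target skeleton with C11H2), (1R,5S,8S,9S,10S)
Conditions: TBAF, AcOH, THF, 0 °C; then DBU (0.2 equiv), CH2Cl2, rt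
Reagents that add atoms: none
Why: Desilylation frees the lactol, which anomerises so that the α‑oxygen adds 5‑exo to the butenolide β‑carbon C10 (biomimetic intramolecular oxa‑Michael); the cis‑fused furofuranone is the only geometrically possible adduct, so C1 (R) and C10 (S) are set by the ring system.

**Step 8**
Reactants: 9; 10, 4‑acetoxybenzaldehyde
Product: 11, β‑acetoxy aldol adduct: 9 bearing CH(OAc)(4‑AcO‑C6H4) on C11 (mixture of C11/C13 diastereomers)
Conditions: LDA, THF, −78 °C; 10; then Ac2O, −78 → 0 °C
Reagents that add atoms: 10, CC(=O)Oc1ccc(C=O)cc1; acetic anhydride, CC(=O)OC(C)=O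
Why: Aldol addition of the lactone lithium enolate (the only acidic C–H) to the aldehyde, with in‑situ O‑acetylation that also restores any aryl acetate lost; the new C11/C13 centres are removed in step 9.

**Step 9**
Reactants: 11
Product: 12, 3‑O‑acetylprismatomerin (target)
Conditions: DBU, CH2Cl2, 0 °C → rt
Reagents that add atoms: none
Why: E1cB loss of acetate gives the thermodynamically preferred E‑benzylidene lactone (aryl anti to the lactone C=O), and the exocyclic acetate leaves in preference to the ring acetal oxygen.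

## Compound list

1 | genipin, methyl (1R,4aS,7aS)‑1‑hydroxy‑7‑(hydroxymethyl)‑1,4a,5,7a‑tetrahydrocyclopenta[c]pyran‑4‑carboxylate | COC(=O)C1=CO[C@@H](O)[C@@H]2C(CO)=CC[C@H]12 | starting material
2 | 10‑oxogenipin (enal lactol) | COC(=O)C1=CO[C@@H](O)[C@@H]2C(C=O)=CC[C@H]12 | intermediate
3 | 1‑O‑TBS‑10‑oxogenipin | COC(=O)C1=CO[C@@H](O[Si](C)(C)C(C)(C)C)[C@@H]2C(C=O)=CC[C@H]12 | intermediate
4 | methyl bis(2,2,2‑trifluoroethyl)phosphonoacetate | COC(=O)CP(=O)(OCC(F)(F)F)OCC(F)(F)F | starting material
5 | Z‑dienoate | COC(=O)C1=CO[C@@H](O[Si](C)(C)C(C)(C)C)[C@@H]2C(/C=C\C(=O)OC)=CC[C@H]12 | intermediate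
6 | 7β,8β‑epoxy Z‑enoate | COC(=O)C1=CO[C@@H](O[Si](C)(C)C(C)(C)C)[C@@H]2[C@@]3(/C=C\C(=O)OC)O[C@H]3C[C@H]12 | intermediate
7 | 7α‑phenylseleno spiro‑butenolide | COC(=O)C1=CO[C@@H](O[Si](C)(C)C(C)(C)C)[C@@H]2[C@]3(C=CC(=O)O3)[C@H]([Se]c4ccccc4)C[C@H]12 | intermediate
8 | 1‑O‑TBS spiro‑butenolide diene | COC(=O)C1=CO[C@@H](O[Si](C)(C)C(C)(C)C)[C@@H]2[C@]3(C=CC(=O)O3)C=C[C@H]12 | intermediate
9 | tetracyclic lactone (C11H2) | COC(=O)C1=CO[C@@H]2O[C@H]3CC(=O)O[C@]34C=C[C@H]1[C@H]24 | intermediate
10 | 4‑acetoxybenzaldehyde | CC(=O)Oc1ccc(C=O)cc1 | starting material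
11 | β‑acetoxy aldol adduct (C11/C13 diastereomer mixture) | COC(=O)C1=CO[C@@H]2O[C@H]3C(C(OC(C)=O)c4ccc(OC(C)=O)cc4)C(=O)O[C@]34C=C[C@H]1[C@H]24 | intermediate
12 | 3‑O‑acetylprismatomerin, (1R,5S,8S,9S,10S), E | COC(=O)C1=CO[C@@H]2O[C@H]3/C(=C\c4ccc(OC(C)=O)cc4)C(=O)O[C@]34C=C[C@H]1[C@H]24 | target

## Totals and risks

Total step count: 9. Longest linear sequence: 9 steps (fully linear from genipin).

Steps most likely to fail:

1. **Steps 4–5 (β‑epoxidation of the dienoate, then α‑face selenolate opening at C7, which together set C8).** Poor face or site selectivity, or selenolate conjugate addition, would erode the spiro centre. Fallback: do the oxygen transposition before chain extension. Convert genipin to its 1‑O‑methyl acetal, run a VO(acac)2/TBHP hydroxyl‑directed epoxidation, open at C7 with PhSeH/Ti(OiPr)4 and eliminate the selenoxide to the 8β‑hydroxy‑Δ6 diol. Then oxidise C10 with TEMPO/PhI(OAc)2 and use Z‑olefination with spontaneous lactonisation to reach the same butenolide.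

2. **Step 7 (lactol release and oxa‑Michael).** The free lactol can ring‑open to the dialdehyde and expel the C8 carboxylate by E1cB. Fallback: build the C1–O–C10 acetal before the lactone. From the 8‑hydroxy‑10‑aldehyde with free C1–OH, trap the aldehyde as the bridged C1–O–C10 lactol, acetylate, and add the silyl ketene acetal of methyl acetate under BF3·OEt2 on the convex face (oxocarbenium C‑glycosylation). Lactonisation with the C8–OH then gives 9 without a free butenolide lactol.

3. **Step 8 (aldol of a lactone enolate carrying a β‑alkoxy leaving group).** Retro‑oxa‑Michael or low conversion is possible. Fallback: reverse the order biomimetically. Hydroxybenzylate butenolide 8 at C11 with aldehyde 10 (Morita–Baylis–Hillman, or PhSeLi Michael/aldol followed by selenoxide elimination) and acetylate. Fluoride unmasking of C1–OH then triggers oxa‑Michael/E1cB (SN2′) closure straight to the E‑benzylidene target, with no lactone enolate involved.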